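**Retrosynthetic overview**

1. The target is reached by removing four methoxymethyl (MOM) ethers from the tetra-MOM (2S)-flavanone; no ring is formed after the key step.
2. Key disconnection: the pyranone ring (ring C) is opened at O1–C8a and C4–C4a at once. This gives a 3,5-bis(MOM-oxy)-4-prenylbenzyne (ring A, triple bond across C4a/C8a) and an (S)-3-aryl-3-silyloxy Weinreb amide (O1–C2–C3–C4 carrying ring B). Ring C is the only ring made in the route.
3. Enabling feature: O1 and the C4 carbonyl sit on the adjacent ring-fusion carbons C8a and C4a, and the C5 oxygen flanks C4a. In the aryne this oxygen polarises the triple bond so that the alkoxide bonds to C8a and the carbanion appears at C4a, six atoms from the acyl carbon.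
4. Aryne precursor: resorcinol → bis-MOM ether → C2 prenylation → C–H borylation/oxidation para to the prenyl group → carbamate-directed ortho-silylation → silyl triflate. Ring A stays mirror-symmetric until the silylation.
5. Alkoxide partner: 3',4'-dihydroxyacetophenone → bis-MOM ether → β-keto ester → asymmetric transfer hydrogenation (sets C2) → Weinreb amide → TMS ether.

Key step: step 12

Remark on the chemistry: the target is the (2S)-flavanone; the carbinol carbon of the open-chain partner carries the same descriptor (S), because no bond to it is made or broken later and the CIP order O > aryl > CH2 > H does not change.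

**Route**

Step 1
Reactants: 1 resorcinol
Product: 2 1,3-bis(methoxymethoxy)benzene
Conditions: NaH, MOMCl, DMF, 0 °C → rt
Reagents that add atoms: chloromethyl methyl ether (MOMCl), COCCl
Why: Williamson etherification of both phenoxides with the reactive α-chloro ether should be clean; no stereocentre is involved.

Step 2
Reactants: 2 1,3-bis(methoxymethoxy)benzene; 3 prenyl bromide (1-bromo-3-methylbut-2-ene)
Product: 5 1,3-bis(methoxymethoxy)-2-(3-methylbut-2-en-1-yl)benzene, via 2,6-bis(methoxymethoxy)phenyllithium 4 (not isolated)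
Conditions: n-BuLi, THF, 0 °C → rt; then CuI (10 mol %), 3, −78 °C → rt
Reagents that add atoms: none
Why: Directed ortho-metalation, in which the two MOM-oxy groups cooperate to place lithium at C2 between them, followed by copper-catalysed allylic substitution at the primary carbon of prenyl bromide.

Step 3
Reactants: 5 1,3-bis(methoxymethoxy)-2-(3-methylbut-2-en-1-yl)benzene
Product: 7 3,5-bis(methoxymethoxy)-4-(3-methylbut-2-en-1-yl)phenol, via aryl pinacol boronate 6 (not isolated)
Conditions: [Ir(OMe)(cod)]2 (1.5 mol %), dtbpy (3 mol %), B2pin2 (0.55 equiv), THF, 60 °C; then 30% H2O2, 1 M NaOH, 0 °C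
Reagents that add atoms: hydrogen peroxide, OO (the phenol oxygen); bis(pinacolato)diboron, CC1(C)OB(OC1(C)C)B1OC(C)(C)C(C)(C)O1 (boron of 6 only, not retained in 7)
Why: Iridium-catalysed C–H borylation is sterically controlled and should select the only ring C–H without an ortho substituent (para to the prenyl group), the trisubstituted alkene being a poor substrate for the catalyst; alkaline peroxide oxidation of the C–B bond then gives the mirror-symmetric phenol.

Step 4
Reactants: 7 3,5-bis(methoxymethoxy)-4-(3-methylbut-2-en-1-yl)phenol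
Product: 8 3,5-bis(methoxymethoxy)-4-(3-methylbut-2-en-1-yl)phenyl N-isopropylcarbamate
Conditions: i-PrNCO, Et3N (cat.), CH2Cl2, rt
Reagents that add atoms: isopropyl isocyanate, CC(C)N=C=O
Why: Base-catalysed addition of the phenol to the isocyanate (carbamoylation) installs a strong ortho-directing group that can later be removed under mild base.

Step 5
Reactants: 8 3,5-bis(methoxymethoxy)-4-(3-methylbut-2-en-1-yl)phenyl N-isopropylcarbamate
Product: 12 3,5-bis(methoxymethoxy)-4-(3-methylbut-2-en-1-yl)-2-(trimethylsilyl)phenyl N-isopropylcarbamate, via N-TBS carbamate 9 (not isolated), via ortho-lithiated N-TBS carbamate 10 (not isolated), via N-TBS C-TMS carbamate 11 (not isolated)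
Conditions: TBSOTf, TMEDA, Et2O, 0 °C → rt; then n-BuLi, TMEDA, −78 °C; then TMSCl, −78 °C → rt; aq. NaHSO4 work-up, 0 °C
Reagents that add atoms: chlorotrimethylsilane, C[Si](C)(C)Cl; tert-butyldimethylsilyl triflate, CC(C)(C)[Si](C)(C)OS(=O)(=O)C(F)(F)F (N-silyl group of 9–11 only, not retained in 12)
Why: Directed ortho-metalation, in which the transiently N-silylated carbamate and the neighbouring MOM-oxy group jointly direct lithiation to the carbon between them (the two such positions are equivalent by symmetry); TMSCl traps the aryllithium and the N–Si bond is hydrolysed on work-up.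

Step 6
Reactants: 12 3,5-bis(methoxymethoxy)-4-(3-methylbut-2-en-1-yl)-2-(trimethylsilyl)phenyl N-isopropylcarbamate
Product: 14 3,5-bis(methoxymethoxy)-4-(3-methylbut-2-en-1-yl)-2-(trimethylsilyl)phenyl trifluoromethanesulfonate, via 2-silylphenol 13 (not isolated)
Conditions: DBU, Et2NH, MeCN, 40 °C; then PhNTf2, rt
Reagents that add atoms: N-phenylbis(trifluoromethanesulfonimide), O=S(=O)(N(c1ccccc1)S(=O)(=O)C(F)(F)F)C(F)(F)F
Why: E1cB cleavage of the N–H carbamate by DBU releases the phenoxide and isopropyl isocyanate (scavenged by diethylamine as a urea), and the phenoxide is triflated in the same flask (one-pot carbamate cleavage and O-sulfonylation).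

Step 7
Reactants: 15 3',4'-dihydroxyacetophenone
Product: 16 1-[3,4-bis(methoxymethoxy)phenyl]ethan-1-one
Conditions: MOMCl, K2CO3, acetone, 0 °C → 40 °C
Reagents that add atoms: chloromethyl methyl ether (MOMCl), COCCl
Why: Williamson etherification of the catechol; the carbonate base is too weak to alkylate the ketone at carbon.

Step 8
Reactants: 16 1-[3,4-bis(methoxymethoxy)phenyl]ethan-1-one
Product: 17 ethyl 3-[3,4-bis(methoxymethoxy)phenyl]-3-oxopropanoate
Conditions: NaH, (EtO)2CO, THF, reflux; then AcOH, 0 °C
Reagents that add atoms: diethyl carbonate, CCOC(=O)OCC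
Why: Crossed Claisen condensation of the methyl ketone enolate with diethyl carbonate, driven by deprotonation of the β-keto ester formed.

Step 9
Reactants: 17 ethyl 3-[3,4-bis(methoxymethoxy)phenyl]-3-oxopropanoate
Product: 18 ethyl (3S)-3-[3,4-bis(methoxymethoxy)phenyl]-3-hydroxypropanoate
Conditions: RuCl(p-cymene)[(S,S)-TsDPEN] (1 mol %), HCO2H/Et3N (5:2), DMF, 40 °C
Reagents that add atoms: none
Why: Noyori–Ikariya asymmetric transfer hydrogenation, in which the (S,S)-ligated ruthenium hydride attacks the ketone face fixed by the CH–π contact between the η6-arene and the substrate aryl ring; for an aryl ketone with an sp3 α-carbon this should give the (S)-carbinol, the future C2.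

Step 10
Reactants: 18 ethyl (3S)-3-[3,4-bis(methoxymethoxy)phenyl]-3-hydroxypropanoate
Product: 19 (3S)-3-[3,4-bis(methoxymethoxy)phenyl]-3-hydroxy-N-methoxy-N-methylpropanamide
Conditions: MeNHOMe·HCl, i-PrMgCl, THF, −20 → 0 °C
Reagents that add atoms: N,O-dimethylhydroxylamine hydrochloride, CNOC.Cl
Why: Aminolysis of the ester by the chloromagnesium amide of N,O-dimethylhydroxylamine (Weinreb amide synthesis) proceeds on the magnesium alkoxide at low temperature and does not touch the carbinol stereocentre.

Step 11
Reactants: 19 (3S)-3-[3,4-bis(methoxymethoxy)phenyl]-3-hydroxy-N-methoxy-N-methylpropanamide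
Product: 20 (3S)-3-[3,4-bis(methoxymethoxy)phenyl]-N-methoxy-N-methyl-3-(trimethylsilyloxy)propanamide
Conditions: 1-(trimethylsilyl)imidazole, CH2Cl2, rt; filtration through neutral alumina
Reagents that add atoms: 1-(trimethylsilyl)imidazole, C[Si](C)(C)n1ccnc1
Why: Neutral, salt-free O-silylation turns the alcohol into a latent alkoxide that fluoride can release without any proton source; the configuration is untouched.

Step 12
Reactants: 14 3,5-bis(methoxymethoxy)-4-(3-methylbut-2-en-1-yl)-2-(trimethylsilyl)phenyl trifluoromethanesulfonate; 20 (3S)-3-[3,4-bis(methoxymethoxy)phenyl]-N-methoxy-N-methyl-3-(trimethylsilyloxy)propanamide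
Product: 25 (2S)-2-[3,4-bis(methoxymethoxy)phenyl]-5,7-bis(methoxymethoxy)-6-(3-methylbut-2-en-1-yl)-2,3-dihydro-4H-chromen-4-one, via aryne 21 (not isolated), via potassium alkoxide 22 (not isolated), via aryl anion 23 (not isolated), via tetrahedral amino alkoxide 24 (not isolated)
Conditions: KF, 18-crown-6, THF, 0 °C → rt; then AcOH, 0 °C
Reagents that add atoms: none
Why: Proposed new method: fluoride is expected to unmask both partners without a proton source, converting 14 into aryne 21 and silyl ether 20 into potassium alkoxide 22, which adds to the aryne carbon remote from the flanking MOM-oxy group (the future C8a) so that aryl anion 23 appears at the future C4a and attacks the tethered Weinreb amide to give tetrahedral amino alkoxide 24, which collapses to the ketone only on the acetic acid quench. The closest known reaction type is the fluoride-mediated annulation of arynes with salicylate esters to xanthones (aryloxide addition, then intramolecular acyl substitution), together with the insertion of arynes into the C–O bond of carboxylic acids; what is new is an aliphatic β-alkoxide paired with an amide acceptor. The pyranone ring closes by a 6-exo-trig acyl substitution that follows the intermolecular O–aryl bond formation, so the O1–C8a and C4–C4a bonds are made in one operation. No stereocentre is created: C2 comes from 20 with no bond to it made or broken, and the transient C4 centre of 24 is lost on collapse. The step needs regioselective alkoxide addition, which the inductively withdrawing oxygen next to one aryne carbon should secure by distorting the triple bond (as in 3-alkoxy- and 3,5-dialkoxybenzynes), and it needs acylation to outrun protonation, silylation or β-elimination of 23, which the absence of O–H donors and the intramolecular six-membered attack should secure. Holding the product as 24 until the quench means that no enolisable chromanone is exposed to base, so ring opening to the chalcone and racemisation at C2 should be avoided.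

Step 13
Reactants: 25 (2S)-2-[3,4-bis(methoxymethoxy)phenyl]-5,7-bis(methoxymethoxy)-6-(3-methylbut-2-en-1-yl)-2,3-dihydro-4H-chromen-4-one
Product: 26 (2S)-2-(3,4-dihydroxyphenyl)-5,7-dihydroxy-6-(3-methylbut-2-en-1-yl)-2,3-dihydro-4H-chromen-4-one
Conditions: 3 M aq. HCl, MeOH, 40 °C
Reagents that add atoms: none
Why: Acid-catalysed acetal exchange with methanol (MOM cleavage) should remove all four protecting groups under conditions mild enough that the prenyl alkene is not protonated and the C2–O1 bond is not ionised, so C2 keeps its configuration.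

**Compound list**

1 | resorcinol | Oc1cccc(O)c1 | starting material
2 | 1,3-bis(methoxymethoxy)benzene | COCOc1cccc(OCOC)c1 | intermediate
3 | prenyl bromide (1-bromo-3-methylbut-2-ene) | CC(C)=CCBr | starting material
4 | 2,6-bis(methoxymethoxy)phenyllithium | COCOc1cccc(OCOC)c1[Li] | intermediate (not isolated)
5 | 1,3-bis(methoxymethoxy)-2-(3-methylbut-2-en-1-yl)benzene | COCOc1cccc(OCOC)c1CC=C(C)C | intermediate
6 | 2-[3,5-bis(methoxymethoxy)-4-(3-methylbut-2-en-1-yl)phenyl]-4,4,5,5-tetramethyl-1,3,2-dioxaborolane | COCOc1cc(B2OC(C)(C)C(C)(C)O2)cc(OCOC)c1CC=C(C)C | intermediate (not isolated)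
7 | 3,5-bis(methoxymethoxy)-4-(3-methylbut-2-en-1-yl)phenol | COCOc1cc(O)cc(OCOC)c1CC=C(C)C | intermediate
8 | 3,5-bis(methoxymethoxy)-4-(3-methylbut-2-en-1-yl)phenyl N-isopropylcarbamate | COCOc1cc(OC(=O)NC(C)C)cc(OCOC)c1CC=C(C)C | intermediate
9 | 3,5-bis(methoxymethoxy)-4-(3-methylbut-2-en-1-yl)phenyl N-(tert-butyldimethylsilyl)-N-isopropylcarbamate | COCOc1cc(OC(=O)N(C(C)C)[Si](C)(C)C(C)(C)C)cc(OCOC)c1CC=C(C)C | intermediate (not isolated)
10 | 2-lithio derivative of 9 | COCOc1cc(OC(=O)N(C(C)C)[Si](C)(C)C(C)(C)C)c([Li])c(OCOC)c1CC=C(C)C | intermediate (not isolated)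
11 | 3,5-bis(methoxymethoxy)-4-(3-methylbut-2-en-1-yl)-2-(trimethylsilyl)phenyl N-(tert-butyldimethylsilyl)-N-isopropylcarbamate | COCOc1cc(OC(=O)N(C(C)C)[Si](C)(C)C(C)(C)C)c([Si](C)(C)C)c(OCOC)c1CC=C(C)C | intermediate (not isolated)
12 | 3,5-bis(methoxymethoxy)-4-(3-methylbut-2-en-1-yl)-2-(trimethylsilyl)phenyl N-isopropylcarbamate | COCOc1cc(OC(=O)NC(C)C)c([Si](C)(C)C)c(OCOC)c1CC=C(C)C | intermediate
13 | 3,5-bis(methoxymethoxy)-4-(3-methylbut-2-en-1-yl)-2-(trimethylsilyl)phenol (formed as its DBU salt) | COCOc1cc(O)c([Si](C)(C)C)c(OCOC)c1CC=C(C)C | intermediate (not isolated)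
14 | 3,5-bis(methoxymethoxy)-4-(3-methylbut-2-en-1-yl)-2-(trimethylsilyl)phenyl trifluoromethanesulfonate | COCOc1cc(OS(=O)(=O)C(F)(F)F)c([Si](C)(C)C)c(OCOC)c1CC=C(C)C | intermediate
15 | 3',4'-dihydroxyacetophenone | CC(=O)c1ccc(O)c(O)c1 | starting material
16 | 1-[3,4-bis(methoxymethoxy)phenyl]ethan-1-one | CC(=O)c1ccc(OCOC)c(OCOC)c1 | intermediate
17 | ethyl 3-[3,4-bis(methoxymethoxy)phenyl]-3-oxopropanoate | CCOC(=O)CC(=O)c1ccc(OCOC)c(OCOC)c1 | intermediate
18 | ethyl (3S)-3-[3,4-bis(methoxymethoxy)phenyl]-3-hydroxypropanoate | CCOC(=O)C[C@@H](c1ccc(OCOC)c(OCOC)c1)O | intermediate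
19 | (3S)-3-[3,4-bis(methoxymethoxy)phenyl]-3-hydroxy-N-methoxy-N-methylpropanamide | CON(C)C(=O)C[C@@H](c1ccc(OCOC)c(OCOC)c1)O | intermediate
20 | (3S)-3-[3,4-bis(methoxymethoxy)phenyl]-N-methoxy-N-methyl-3-(trimethylsilyloxy)propanamide | CON(C)C(=O)C[C@@H](c1ccc(OCOC)c(OCOC)c1)O[Si](C)(C)C | intermediate
21 | 3,5-bis(methoxymethoxy)-4-(3-methylbut-2-en-1-yl)benzyne (1,2-didehydrobenzene) | CC(C)=CCC1=C(OCOC)C#CC=C1OCOC | intermediate (not isolated)
22 | potassium (1S)-1-[3,4-bis(methoxymethoxy)phenyl]-3-[methoxy(methyl)amino]-3-oxopropan-1-olate | CON(C)C(=O)C[C@@H](c1ccc(OCOC)c(OCOC)c1)[O-].[K+] | intermediate (not isolated)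
23 | potassium 2-aryloxy-6-(methoxymethoxy)phenyl anion, the adduct of 22 and 21 | CON(C)C(=O)C[C@@H](c1ccc(OCOC)c(OCOC)c1)Oc1cc(OCOC)c(CC=C(C)C)c(OCOC)[c-]1.[K+] | intermediate (not isolated)
24 | potassium (2S)-2-[3,4-bis(methoxymethoxy)phenyl]-4-[methoxy(methyl)amino]-5,7-bis(methoxymethoxy)-6-(3-methylbut-2-en-1-yl)chroman-4-olate (C4 unassigned) | CC(C)=CCc1c(OCOC)cc2c(c1OCOC)C([O-])(N(C)OC)C[C@@H](c1ccc(OCOC)c(OCOC)c1)O2.[K+] | intermediate (not isolated)
25 | (2S)-2-[3,4-bis(methoxymethoxy)phenyl]-5,7-bis(methoxymethoxy)-6-(3-methylbut-2-en-1-yl)-2,3-dihydro-4H-chromen-4-one | CC(C)=CCc1c(OCOC)cc2c(c1OCOC)C(=O)C[C@@H](c1ccc(OCOC)c(OCOC)c1)O2 | intermediate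
26 | (2S)-2-(3,4-dihydroxyphenyl)-5,7-dihydroxy-6-(3-methylbut-2-en-1-yl)-2,3-dihydro-4H-chromen-4-one | CC(C)=CCc1c(O)cc2c(c1O)C(=O)C[C@@H](c1ccc(O)c(O)c1)O2 | target

**Step count and risks**

Total step count: 13. Longest linear sequence: 8 steps (steps 1–6, 12 and 13, from resorcinol).

Steps most likely to fail:

1. Step 12 (proposed new method). What may go wrong: the aryl anion is quenched before ring closure (by adventitious protons, by silicon electrophiles, or by the α-C–H of the amide with ensuing β-elimination), or the free alkoxide undergoes retro-aldol cleavage or attacks the sulfonyl sulfur before the aryne is generated. Fallback (known chemistry, the same two bonds made one after the other): it sets out from phenol 7 and β-keto ester 17 and comes back to the route at 25. Iodination of 7 ortho to the hydroxyl (NIS, CH2Cl2, −40 °C) should give 2-iodo-3,5-bis(methoxymethoxy)-4-(3-methylbut-2-en-1-yl)phenol F1. Transfer hydrogenation of 17 with the enantiomeric catalyst, RuCl(p-cymene)[(R,R)-TsDPEN], should give ethyl (3R)-3-[3,4-bis(methoxymethoxy)phenyl]-3-hydroxypropanoate F2, which is converted as in step 10 into (3R)-3-[3,4-bis(methoxymethoxy)phenyl]-3-hydroxy-N-methoxy-N-methylpropanamide F3. Mitsunobu etherification of F1 with F3 (PPh3, DIAD, toluene, 0 °C) forms the aryl–O bond with inversion and should give (3S)-3-[3,4-bis(methoxymethoxy)phenyl]-3-[2-iodo-3,5-bis(methoxymethoxy)-4-(3-methylbut-2-en-1-yl)phenoxy]-N-methoxy-N-methylpropanamide F4. Iodine–lithium exchange (n-BuLi, THF, −100 °C) with ring closure of the aryllithium onto the Weinreb amide (Parham cyclisation) should then give 25 after aqueous work-up.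

2. Step 5. What may go wrong: loss of a MOM group promoted by the silyl triflate during the transient N-silylation, or competing deprotonation at the benzylic–allylic CH2 of the prenyl group. Fallback (halogenation and retro-Brook shift instead of carbamate-directed metalation): it sets out from phenol 7 and comes back at 14. Ortho-bromination (NBS, CH2Cl2, −78 °C) should give 2-bromo-3,5-bis(methoxymethoxy)-4-(3-methylbut-2-en-1-yl)phenol F5, and O-silylation (HMDS, THF, 65 °C) its trimethylsilyl ether, [2-bromo-3,5-bis(methoxymethoxy)-4-(3-methylbut-2-en-1-yl)phenoxy]trimethylsilane F6. Bromine–lithium exchange (n-BuLi, THF, −78 °C) triggers the 1,3 O→C silyl shift to the lithium salt of 13, which is triflated in the same flask (Tf2O, −78 °C) to give 14.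

3. Step 13. What may go wrong: acid-catalysed cyclisation of the prenyl group onto the flanking 5- or 7-hydroxyl (chroman formation), or partial racemisation through ring opening on prolonged heating. Fallback (non-protic silyl transfer instead of Brønsted acidolysis): it sets out from 25 and comes back at 26. TMSOTf and 2,2'-bipyridyl (CH2Cl2, 0 °C) should exchange each aryl MOM ether for a trimethylsilyl ether, giving (2S)-2-[3,4-bis(trimethylsilyloxy)phenyl]-6-(3-methylbut-2-en-1-yl)-5,7-bis(trimethylsilyloxy)-2,3-dihydro-4H-chromen-4-one F7; hydrolysis of the four aryl silyl ethers at neutral pH (H2O, MeOH, rt) then gives 26.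

**Further compounds**

F1 | step 12 | 2-iodo-3,5-bis(methoxymethoxy)-4-(3-methylbut-2-en-1-yl)phenol | COCOc1cc(O)c(I)c(OCOC)c1CC=C(C)C
F2 | step 12 | ethyl (3R)-3-[3,4-bis(methoxymethoxy)phenyl]-3-hydroxypropanoate | CCOC(=O)C[C@H](c1ccc(OCOC)c(OCOC)c1)O
F3 | step 12 | (3R)-3-[3,4-bis(methoxymethoxy)phenyl]-3-hydroxy-N-methoxy-N-methylpropanamide | CON(C)C(=O)C[C@H](c1ccc(OCOC)c(OCOC)c1)O
F4 | step 12 | (3S)-3-[3,4-bis(methoxymethoxy)phenyl]-3-[2-iodo-3,5-bis(methoxymethoxy)-4-(3-methylbut-2-en-1-yl)phenoxy]-N-methoxy-N-methylpropanamide | CON(C)C(=O)C[C@@H](c1ccc(OCOC)c(OCOC)c1)Oc1cc(OCOC)c(CC=C(C)C)c(OCOC)c1I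
F5 | step 5 | 2-bromo-3,5-bis(methoxymethoxy)-4-(3-methylbut-2-en-1-yl)phenol | COCOc1cc(O)c(Br)c(OCOC)c1CC=C(C)C
F6 | step 5 | [2-bromo-3,5-bis(methoxymethoxy)-4-(3-methylbut-2-en-1-yl)phenoxy]trimethylsilane | COCOc1cc(O[Si](C)(C)C)c(Br)c(OCOC)c1CC=C(C)C
F7 | step 13 | (2S)-2-[3,4-bis(trimethylsilyloxy)phenyl]-6-(3-methylbut-2-en-1-yl)-5,7-bis(trimethylsilyloxy)-2,3-dihydro-4H-chromen-4-one | CC(C)=CCc1c(O[Si](C)(C)C)cc2c(c1O[Si](C)(C)C)C(=O)C[C@@H](c1ccc(O[Si](C)(C)C)c(O[Si](C)(C)C)c1)O2
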